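The furofuran is disconnected at C8–C8′ and, through a latent cyclobutane, at the C9–O–C7′ linkage. One intramolecular [2+2] photocycloaddition of an (R)-1-aryl-3-borylallyl sinapyl ether (ring B O-benzyl, ring C O-TIPS, (E)-alkenyl-Bpin) forms C8–C8′ and C9–C7′, closing the C7–O–C9′–C8′–C8 tetrahydrofuran and a cyclobutane. The step exploits the cis fusion of the two tetrahydrofuran rings at bridgeheads C8 and C8′, the only fusion a bicyclo[3.2.0]heptane allows, while C7 directs the face. Oxidation at boron and Baeyer–Villiger insertion of oxygen into C9–C7′ then give the second ring; the threo (7″S,8″S) glycerol aryl ether on ring B is added last by an Evans syn-aldol.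

Key step: step 8

Remarks
- Numbering: C7, C8, C9 belong to the ring B (guaiacyl) half, C7′, C8′, C9′ to the ring C (syringyl) half, and C7″, C8″, C9″ to the glycerol unit that carries ring A.
- Abbreviations: ArB = 4-(benzyloxy)-3-methoxyphenyl; ArC = 3,5-dimethoxy-4-[(triisopropylsilyl)oxy]phenyl; ArA = 3-methoxy-4-[(triisopropylsilyl)oxy]phenyl; Bpin = 4,4,5,5-tetramethyl-1,3,2-dioxaborolan-2-yl; O-TIPS-sinapyl = (E)-3-ArC-prop-2-en-1-yl.
- The 3-oxabicyclo[3.2.0]heptanes of steps 8 to 10 are numbered C1 = C8, C2 = C7, O3, C4 = C9′, C5 = C8′, C6 = C7′, C7 = C9.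
- Assumption: 4-(benzyloxy)-3-methoxybenzaldehyde and (R)-4-benzyl-3-(chloroacetyl)oxazolidin-2-one are taken as catalogue compounds.
- Protecting groups: ring B carries benzyl and rings A and C carry TIPS, so that the alkoxide of step 6 bears no aryl silyl ether and the last step is a buffered fluoride deprotection.
- C7 is set by lipase resolution, because reduction catalysts differentiate an aryl from an alkynyl substituent on a ketone poorly.
- C7′ is not corrected by acid equilibration of the finished furofuran, since acid opens both benzylic C–O bonds and gives exo/endo mixtures. It is set in step 8 and kept by retention in steps 11 and 13.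

Step 1
Reactants: 1 4-(benzyloxy)-3-methoxybenzaldehyde; 2 ethynylmagnesium bromide (HC≡CMgBr)
Product: 4 rac-1-ArB-prop-2-yn-1-yl acetate, via bromomagnesium alkoxide 3 (not isolated)
Conditions: THF, 0 °C; then Ac2O, 0 °C to rt
Reagents that add atoms: acetic anhydride, CC(=O)OC(C)=O
Why: Grignard addition of the acetylide to the aldehyde and O-acetylation of the magnesium alkoxide in the same flask give the racemic propargylic acetate, whose stereocentre is resolved in step 2.

Step 2
Reactants: 4 rac-1-ArB-prop-2-yn-1-yl acetate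
Product: 5 (R)-1-ArB-prop-2-yn-1-ol
Conditions: Novozym 435 (immobilised Candida antarctica lipase B), n-BuOH (4 equiv), MTBE, 40 °C, stopped short of half conversion
Reagents that add atoms: none
Why: Lipase-catalysed kinetic resolution by enantioselective alcoholysis, in which the enzyme deacylates only the ester that places the aryl group in its large pocket and the slim ethynyl group in its medium pocket (the R ester, the same preference as in acylation of 1-arylprop-2-yn-1-ols and 1-arylethanols), so that C7 is set as R and the S acetate stays behind.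

Step 3
Reactants: 6 syringaldehyde
Product: 7 3,5-dimethoxy-4-[(triisopropylsilyl)oxy]benzaldehyde
Conditions: TIPSCl, imidazole, DMAP (cat.), DMF, 40 °C
Reagents that add atoms: triisopropylsilyl chloride, CC(C)[Si](Cl)(C(C)C)C(C)C
Why: Imidazole-promoted silylation of the phenol works on the 2,6-dimethoxyphenol, and the two flanking methoxy groups later shield this silyl ether from bases and nucleophiles.

Step 4
Reactants: 7 3,5-dimethoxy-4-[(triisopropylsilyl)oxy]benzaldehyde; 8 vinylmagnesium bromide (CH2=CHMgBr)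
Product: 9 rac-1-ArC-prop-2-en-1-ol
Conditions: THF, −20 to 0 °C; H2O work-up
Reagents that add atoms: none
Why: Grignard addition of the vinyl nucleophile to the aldehyde, the carbinol centre being left racemic because step 5 removes it.

Step 5
Reactants: 9 rac-1-ArC-prop-2-en-1-ol
Product: 10 (E)-3-ArC-prop-2-en-1-yl bromide (O-TIPS-sinapyl bromide)
Conditions: PBr3 (0.4 equiv), Et2O, 0 °C; used crude
Reagents that add atoms: phosphorus tribromide, BrP(Br)Br
Why: Bromination of a 1-arylallyl alcohol with PBr3 proceeds with allylic transposition (SN2′ or ion-pair collapse) to the conjugated primary (E)-cinnamyl bromide, the thermodynamic product, which erases the carbinol stereocentre.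

Step 6
Reactants: 5 (R)-1-ArB-prop-2-yn-1-ol; 10 O-TIPS-sinapyl bromide
Product: 12 (R)-1-ArB-prop-2-yn-1-yl O-TIPS-sinapyl ether, via sodium alkoxide 11 (not isolated)
Conditions: NaH (1.1 equiv), THF, 0 °C; then 10, Bu4NI (cat.), 0 °C to rt
Reagents that add atoms: none
Why: Williamson ether synthesis by SN2 attack of the secondary alkoxide on the primary allylic bromide, which does not break the C7–O bond, so C7 stays R.

Step 7
Reactants: 12 (R)-1-ArB-prop-2-yn-1-yl O-TIPS-sinapyl ether; 13 pinacolborane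
Product: 14 (R,E)-1-ArB-3-Bpin-prop-2-en-1-yl O-TIPS-sinapyl ether (C7 R; both alkenes E)
Conditions: Cp2ZrHCl (10 mol %), Et3N (10 mol %), toluene, 60 °C
Reagents that add atoms: none
Why: Zirconium-catalysed hydroboration (syn hydrozirconation of the terminal alkyne, then zirconium-to-boron exchange with pinacolborane) puts boron on the terminal carbon with E geometry and leaves the 1,2-disubstituted sinapyl alkene and C7 untouched.

Step 8
Reactants: 14 (R,E)-1-ArB-3-Bpin-prop-2-en-1-yl O-TIPS-sinapyl ether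
Product: 15 2-ArB-6-ArC-7-Bpin-3-oxabicyclo[3.2.0]heptane (C2 R; H1 and H5 cis; both aryl groups exo; epimers at the boron-bearing carbon)
Conditions: [Ir(dF(CF3)ppy)2(dtbbpy)]PF6 (2 mol %), degassed DMSO (0.02 M), 450 nm LEDs, 25 °C
Reagents that add atoms: none
Why: Triplet energy transfer from the photoexcited iridium complex to the ring C styrene gives a 1,2-diradical whose C8′ terminus adds to C8 of the alkenylboronate, and the resulting 1,4-diradical (benzylic at C7′, α-boryl at C9) forms C9–C7′ after intersystem crossing. The closest known reaction type is the visible-light, triplet-sensitised intramolecular [2+2] cycloaddition of styrenes with ether-tethered alkenes, together with sensitised [2+2] cycloadditions that use an alkenylboronate as partner. The tetrahydrofuran closes by 5-exo-trig radical addition and the cyclobutane by radical–radical recombination, the three-atom tether enforcing the fused and not the crossed regiochemistry. C8 and C8′ must be cis because a trans-fused bicyclo[3.2.0]heptane is out of reach; C8 is set relative to C7 by a chair-like 5-exo transition state with ring B pseudo-equatorial, which places ring B trans to the C8–C9 bond; ring C goes to the convex face at C7′ because the benzylic radical terminus rotates freely before closure; C9 is uncontrolled and is erased in step 10. The step needs facial selectivity with respect to the single stereocentre C7, secured by the allylic ring B substituent, and selective sensitisation of the styrene, secured by the much higher triplet energy of the non-conjugated alkenylboronate; E/Z isomerisation is harmless because both isomers feed the same diradical.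

Step 9
Reactants: 15 2-ArB-6-ArC-7-Bpin-3-oxabicyclo[3.2.0]heptane
Product: 16 2-ArB-6-ArC-3-oxabicyclo[3.2.0]heptan-7-ol (epimers at the carbinol carbon; other centres as in 15)
Conditions: NaBO3·4H2O (4 equiv), THF/H2O (1:1), rt
Reagents that add atoms: sodium perborate tetrahydrate, [Na+].[O-]OB=O.O.O.O.O
Why: Oxidation of a secondary alkylboronate by perborate (1,2-shift of carbon from boron to oxygen with retention) is mild enough for the aryl silyl ether, and the C9 epimer mixture is of no consequence because step 10 makes C9 trigonal.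

Step 10
Reactants: 16 2-ArB-6-ArC-3-oxabicyclo[3.2.0]heptan-7-ol
Product: 17 2-ArB-6-ArC-3-oxabicyclo[3.2.0]heptan-7-one (cyclobutanone with the C9 carbonyl; ring C exo)
Conditions: Dess–Martin periodinane (1.5 equiv), NaHCO3, CH2Cl2, 0 °C to rt
Reagents that add atoms: none
Why: Dess–Martin oxidation of the secondary cyclobutanol under buffered conditions gives the strained ketone, whose ring fusion cannot change because a 3-oxabicyclo[3.2.0]heptane exists only cis-fused, while an endo ring C isomer, if present, can relax to exo by enolisation at the benzylic C7′.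

Step 11
Reactants: 17 2-ArB-6-ArC-3-oxabicyclo[3.2.0]heptan-7-one
Product: 18 (3R,3aS,6R,6aR)-6-ArB-3-ArC-tetrahydro-1H,3H-furo[3,4-c]furan-1-one (γ-lactone; C9 carbonyl; ring oxygen between C9 and C7′)
Conditions: mCPBA (1.3 equiv), NaHCO3, CH2Cl2, 0 °C
Reagents that add atoms: 3-chloroperoxybenzoic acid, OOC(=O)c1cccc(Cl)c1
Why: Baeyer–Villiger oxidation, fast for a strained cyclobutanone, in which the benzylic C7′ (better able than the ring-fusion carbon C8 to carry positive charge in the Criegee rearrangement) migrates with retention, so that oxygen enters between C9 and C7′ and ring C stays exo.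

Step 12
Reactants: 18 γ-lactone
Product: 19 {(2R,3S,4S)-2-ArB-4-[(R)-ArC(hydroxy)methyl]oxolan-3-yl}methanol
Conditions: LiAlH4 (1.5 equiv), THF, 0 °C; H2O/NaOH work-up
Reagents that add atoms: none
Why: Hydride reduction of the lactone with LiAlH4 gives the primary C9 alcohol and the benzylic C7′ alcohol without touching any stereocentre.

Step 13
Reactants: 19 {(2R,3S,4S)-2-ArB-4-[(R)-ArC(hydroxy)methyl]oxolan-3-yl}methanol
Product: 21 (1R,3aS,4R,6aS)-1-ArB-4-ArC-tetrahydro-1H,3H-furo[3,4-c]furan, via primary mesylate 20 (not isolated)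
Conditions: MsCl (1.1 equiv), Et3N (3 equiv), CH2Cl2, 0 °C to rt
Reagents that add atoms: none
Why: Selective sulfonylation of the primary hydroxyl and intramolecular Williamson-type 5-exo-tet displacement by the C7′ hydroxyl close the second tetrahydrofuran under basic conditions with retention at C7′ (its C–O bond is not broken), the cis fusion following from the cis C8/C8′ substituents.

Step 14
Reactants: 21 (1R,3aS,4R,6aS)-1-ArB-4-ArC-tetrahydro-1H,3H-furo[3,4-c]furan
Product: 22 4-[(1R,3aS,4R,6aS)-4-ArC-tetrahydro-1H,3H-furo[3,4-c]furan-1-yl]-2-methoxyphenol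
Conditions: H2 (1 atm), 10% Pd/C, EtOAc, rt, stopped at full conversion
Reagents that add atoms: none
Why: Catalytic hydrogenolysis under neutral conditions cleaves the aryl benzyl ether much faster than the dialkyl-type benzylic C–O bonds of the furofuran and leaves the aryl silyl ether and all stereocentres alone.

Step 15
Reactants: 22 ring B phenol; 23 (R)-4-benzyl-3-(chloroacetyl)oxazolidin-2-one
Product: 24 (R)-4-benzyl-3-(2-{4-[(1R,3aS,4R,6aS)-4-ArC-tetrahydro-1H,3H-furo[3,4-c]furan-1-yl]-2-methoxyphenoxy}acetyl)oxazolidin-2-one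
Conditions: K2CO3 (2 equiv), NaI (10 mol %), acetone, 40 °C
Reagents that add atoms: none
Why: Williamson O-alkylation of the phenoxide by the α-chloro imide (iodide-assisted SN2) attaches the glycolate unit without forming a stereocentre.

Step 16
Reactants: 25 vanillin
Product: 26 3-methoxy-4-[(triisopropylsilyl)oxy]benzaldehyde
Conditions: TIPSCl, imidazole, DMF, rt
Reagents that add atoms: triisopropylsilyl chloride, CC(C)[Si](Cl)(C(C)C)C(C)C
Why: Standard imidazole-promoted silylation of the phenol gives the ring A aldehyde with a fluoride-labile protecting group.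

Step 17
Reactants: 24 aryloxyacetyl imide; 26 3-methoxy-4-[(triisopropylsilyl)oxy]benzaldehyde
Product: 28 (R)-4-benzyl-3-[(2R,3S)-3-ArA-3-hydroxy-2-(aryloxy)propanoyl]oxazolidin-2-one (aryloxy = the phenoxy group of 22), via dibutylboron Z-enolate 27 (not isolated)
Conditions: Bu2BOTf (1.2 equiv), Et3N (1.5 equiv), CH2Cl2, −78 to 0 °C; then 26, −78 to 0 °C; pH 7 buffer, MeOH, 30% H2O2, 0 °C
Reagents that add atoms: none
Why: Evans syn-aldol reaction, in which the dibutylboron Z-enolate of the aryloxyacetyl imide reacts through a closed Zimmerman–Traxler chair on the enolate face opposite the benzyl group of the (R)-auxiliary, setting C8″ and C7″ together as the syn (threo) pair that becomes 7″S,8″S.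

Step 18
Reactants: 28 aldol adduct
Product: 29 (1S,2S)-1-ArA-2-{4-[(1R,3aS,4R,6aS)-4-ArC-tetrahydro-1H,3H-furo[3,4-c]furan-1-yl]-2-methoxyphenoxy}propane-1,3-diol
Conditions: LiBH4 (2 equiv), THF, H2O (2 equiv), 0 °C
Reagents that add atoms: none
Why: Reductive cleavage of the N-acyloxazolidinone with LiBH4 gives the primary C9″ alcohol and releases the auxiliary without touching C7″ or C8″.

Step 19
Reactants: 29 bis-TIPS threo diol
Product: 30 (1S,2S)-1-(4-hydroxy-3-methoxyphenyl)-2-{4-[(1R,3aS,4R,6aS)-4-(4-hydroxy-3,5-dimethoxyphenyl)tetrahydro-1H,3H-furo[3,4-c]furan-1-yl]-2-methoxyphenoxy}propane-1,3-diol (CNP0255927.3)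
Conditions: TBAF (2.5 equiv), AcOH (2.5 equiv), THF, 0 °C
Reagents that add atoms: none
Why: Fluoride-mediated desilylation of the two aryl silyl ethers, buffered with acetic acid so that the freed p-hydroxybenzylic ethers do not meet strong base, releases the target without affecting any stereocentre.

Compound list
1 | 4-(benzyloxy)-3-methoxybenzaldehyde | O=Cc1ccc(OCc2ccccc2)c(OC)c1 | starting material
2 | ethynylmagnesium bromide | C#C[Mg]Br | starting material
3 | bromomagnesium alkoxide of racemic 1-ArB-prop-2-yn-1-ol | C#CC(O[Mg]Br)c1ccc(OCc2ccccc2)c(OC)c1 | intermediate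
4 | rac-1-[4-(benzyloxy)-3-methoxyphenyl]prop-2-yn-1-yl acetate | CC(=O)OC(C#C)c1ccc(OCc2ccccc2)c(OC)c1 | intermediate
5 | (R)-1-[4-(benzyloxy)-3-methoxyphenyl]prop-2-yn-1-ol | O[C@H](C#C)c1ccc(OCc2ccccc2)c(OC)c1 | intermediate
6 | syringaldehyde | COc1cc(C=O)cc(OC)c1O | starting material
7 | 3,5-dimethoxy-4-[(triisopropylsilyl)oxy]benzaldehyde | COc1cc(C=O)cc(OC)c1O[Si](C(C)C)(C(C)C)C(C)C | intermediate
8 | vinylmagnesium bromide | C=C[Mg]Br | starting material
9 | rac-1-{3,5-dimethoxy-4-[(triisopropylsilyl)oxy]phenyl}prop-2-en-1-ol | C=CC(O)c1cc(OC)c(O[Si](C(C)C)(C(C)C)C(C)C)c(OC)c1 | intermediate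
10 | (E)-[4-(3-bromoprop-1-en-1-yl)-2,6-dimethoxyphenoxy]triisopropylsilane (O-TIPS-sinapyl bromide) | BrC/C=C/c1cc(OC)c(O[Si](C(C)C)(C(C)C)C(C)C)c(OC)c1 | intermediate
11 | sodium (R)-1-[4-(benzyloxy)-3-methoxyphenyl]prop-2-yn-1-olate | [Na+].[O-][C@H](C#C)c1ccc(OCc2ccccc2)c(OC)c1 | intermediate
12 | (R)-1-ArB-prop-2-yn-1-yl (E)-3-ArC-prop-2-en-1-yl ether | C#C[C@@H](OC/C=C/c1cc(OC)c(O[Si](C(C)C)(C(C)C)C(C)C)c(OC)c1)c2ccc(OCc3ccccc3)c(OC)c2 | intermediate
13 | pinacolborane | B1OC(C)(C)C(C)(C)O1 | starting material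
14 | (R,E)-1-ArB-3-Bpin-prop-2-en-1-yl (E)-3-ArC-prop-2-en-1-yl ether (key-step precursor) | COc1cc(ccc1OCc2ccccc2)[C@H](OC/C=C/c3cc(OC)c(O[Si](C(C)C)(C(C)C)C(C)C)c(OC)c3)/C=C/B4OC(C)(C)C(C)(C)O4 | intermediate
15 | 2-ArB-6-ArC-7-Bpin-3-oxabicyclo[3.2.0]heptane; C2 R, cis-fused, both aryl groups exo, boron-bearing carbon undefined (key-step product) | COc1cc(ccc1OCc2ccccc2)[C@@H]3OC[C@@H]4[C@H]3C(B5OC(C)(C)C(C)(C)O5)[C@H]4c6cc(OC)c(O[Si](C(C)C)(C(C)C)C(C)C)c(OC)c6 | intermediate
16 | 2-ArB-6-ArC-3-oxabicyclo[3.2.0]heptan-7-ol; carbinol carbon undefined, other centres as in 15 | COc1cc(ccc1OCc2ccccc2)[C@@H]3OC[C@@H]4[C@H]3C(O)[C@H]4c5cc(OC)c(O[Si](C(C)C)(C(C)C)C(C)C)c(OC)c5 | intermediate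
17 | 2-ArB-6-ArC-3-oxabicyclo[3.2.0]heptan-7-one; cis-fused, both aryl groups exo | COc1cc(ccc1OCc2ccccc2)[C@@H]3OC[C@@H]4[C@H]3C(=O)[C@H]4c5cc(OC)c(O[Si](C(C)C)(C(C)C)C(C)C)c(OC)c5 | intermediate
18 | (3R,3aS,6R,6aR)-6-ArB-3-ArC-tetrahydro-1H,3H-furo[3,4-c]furan-1-one | COc1cc(ccc1OCc2ccccc2)[C@@H]3OC[C@@H]4[C@H]3C(=O)O[C@H]4c5cc(OC)c(O[Si](C(C)C)(C(C)C)C(C)C)c(OC)c5 | intermediate
19 | {(2R,3S,4S)-2-ArB-4-[(R)-ArC(hydroxy)methyl]oxolan-3-yl}methanol | COc1cc(ccc1OCc2ccccc2)[C@@H]3OC[C@H]([C@H]3CO)[C@@H](O)c4cc(OC)c(O[Si](C(C)C)(C(C)C)C(C)C)c(OC)c4 | intermediate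
20 | primary methanesulfonate of 19 (C9 O-mesylate, C7′ hydroxyl free) | COc1cc(ccc1OCc2ccccc2)[C@@H]3OC[C@H]([C@H]3COS(C)(=O)=O)[C@@H](O)c4cc(OC)c(O[Si](C(C)C)(C(C)C)C(C)C)c(OC)c4 | intermediate
21 | (1R,3aS,4R,6aS)-1-ArB-4-ArC-tetrahydro-1H,3H-furo[3,4-c]furan | COc1cc(ccc1OCc2ccccc2)[C@@H]3OC[C@@H]4[C@H]3CO[C@H]4c5cc(OC)c(O[Si](C(C)C)(C(C)C)C(C)C)c(OC)c5 | intermediate
22 | 4-[(1R,3aS,4R,6aS)-4-ArC-tetrahydro-1H,3H-furo[3,4-c]furan-1-yl]-2-methoxyphenol | COc1cc(ccc1O)[C@@H]2OC[C@@H]3[C@H]2CO[C@H]3c4cc(OC)c(O[Si](C(C)C)(C(C)C)C(C)C)c(OC)c4 | intermediate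
23 | (R)-4-benzyl-3-(chloroacetyl)oxazolidin-2-one | ClCC(=O)N1[C@H](Cc2ccccc2)COC1=O | starting material
24 | (R)-4-benzyl-3-(2-{4-[(1R,3aS,4R,6aS)-4-ArC-tetrahydro-1H,3H-furo[3,4-c]furan-1-yl]-2-methoxyphenoxy}acetyl)oxazolidin-2-one | COc1cc(ccc1OCC(=O)N2[C@H](Cc3ccccc3)COC2=O)[C@@H]4OC[C@@H]5[C@H]4CO[C@H]5c6cc(OC)c(O[Si](C(C)C)(C(C)C)C(C)C)c(OC)c6 | intermediate
25 | vanillin | COc1cc(C=O)ccc1O | starting material
26 | 3-methoxy-4-[(triisopropylsilyl)oxy]benzaldehyde | COc1cc(C=O)ccc1O[Si](C(C)C)(C(C)C)C(C)C | intermediate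
27 | dibutylboron Z-enolate of 24 | CCCCB(CCCC)O/C(=C\Oc1ccc(cc1OC)[C@@H]2OC[C@@H]3[C@H]2CO[C@H]3c4cc(OC)c(O[Si](C(C)C)(C(C)C)C(C)C)c(OC)c4)N5[C@H](Cc6ccccc6)COC5=O | intermediate
28 | (R)-4-benzyl-3-[(2R,3S)-3-ArA-3-hydroxy-2-{4-[(1R,3aS,4R,6aS)-4-ArC-tetrahydro-1H,3H-furo[3,4-c]furan-1-yl]-2-methoxyphenoxy}propanoyl]oxazolidin-2-one | COc1cc([C@H](O)[C@H](C(=O)N2[C@H](Cc3ccccc3)COC2=O)Oc4ccc([C@@H]5OC[C@@H]6[C@H]5CO[C@H]6c7cc(OC)c(O[Si](C(C)C)(C(C)C)C(C)C)c(OC)c7)cc4OC)ccc1O[Si](C(C)C)(C(C)C)C(C)C | intermediate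
29 | (1S,2S)-1-ArA-2-{4-[(1R,3aS,4R,6aS)-4-ArC-tetrahydro-1H,3H-furo[3,4-c]furan-1-yl]-2-methoxyphenoxy}propane-1,3-diol | COc1cc([C@H](O)[C@H](CO)Oc2ccc([C@@H]3OC[C@@H]4[C@H]3CO[C@H]4c5cc(OC)c(O[Si](C(C)C)(C(C)C)C(C)C)c(OC)c5)cc2OC)ccc1O[Si](C(C)C)(C(C)C)C(C)C | intermediate
30 | (1S,2S)-1-(4-hydroxy-3-methoxyphenyl)-2-{4-[(1R,3aS,4R,6aS)-4-(4-hydroxy-3,5-dimethoxyphenyl)tetrahydro-1H,3H-furo[3,4-c]furan-1-yl]-2-methoxyphenoxy}propane-1,3-diol | COc1cc([C@H](O)[C@H](CO)Oc2ccc([C@@H]3OC[C@@H]4[C@H]3CO[C@H]4c3cc(OC)c(O)c(OC)c3)cc2OC)ccc1O | target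

Total step count: 19
Longest linear sequence: 16 steps (steps 3 to 15 and 17 to 19, from syringaldehyde)

Steps most likely to fail

1. Step 8. The 5-exo closure may discriminate poorly between the two faces of the alkenylboronate, which would put the C8/C8′ pair on the wrong side of ring B. The electron-rich styrene may also be oxidised by the excited sensitiser and oligomerise instead of cyclising. The fallback makes the same C8–C8′ bond with a ground-state radical and sets out from alcohol 5. Partial hydrogenation of the alkyne (H2, Pd/CaCO3 poisoned with Pb(OAc)2, quinoline, EtOAc) gives (R)-1-ArB-prop-2-en-1-ol F1. Hydroxyl-directed epoxidation of the vinyl group (VO(acac)2 cat., t-BuOOH, CH2Cl2, 0 °C) gives the epoxy alcohol F2, whose oxirane carbon may have either configuration because it becomes a radical. Williamson etherification with bromide 10 (NaH, THF, 0 °C) gives the epoxy ether F3. Treatment of F3 with Cp2TiCl (trivalent titanium, made in the flask from Cp2TiCl2 and Zn dust) in THF at rt opens the epoxide homolytically to the C8 radical. Its 5-exo-trig addition to the sinapyl alkene gives the 2,3-trans-3,4-cis tetrahydrofuran and the C7′ benzylic radical. Iodine then turns C7′ into a benzylic electrophile that the C9 titanium alkoxide captures from the convex side. This closes the second ring and returns to the route at furofuran 21, so steps 7 to 13 are bypassed.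

2. Step 11. The ring-fusion carbon C8 may migrate in competition with C7′, which would insert oxygen on the wrong side of the carbonyl, and the peracid may attack the electron-rich rings. The fallback cleaves the C9–C7′ bond by a route whose regiochemistry is fixed by enolisation, and sets out from ketone 17. Deprotonation (KN(SiMe3)2, THF, −78 °C) takes place at the benzylic C7′, the more acidic α-position, and 2-(phenylsulfonyl)-3-phenyloxaziridine then gives the C7′-hydroxy ketone F4. Cleavage of this α-ketol with Pb(OAc)4 in MeOH/toluene at 0 °C gives the keto ester F5 (methyl ester at C9, aryl ketone at C7′). LiAlH4 in THF at 0 °C gives the diol F6 as a mixture of C7′ epimers. Ring closure through the C7′ benzylic cation under kinetic control (camphorsulfonic acid cat., CH2Cl2, 0 °C, short contact; attack of the C9 hydroxyl from the convex side places ring C exo) returns to the route at furofuran 21.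

3. Step 17. Enolisation of the bulky aryloxyacetyl imide may be incomplete, the syn selectivity may erode, or the adduct of the electron-rich aldehyde may undergo retro-aldol cleavage during work-up. The fallback builds the threo unit by carbenoid O–H insertion and dynamic reduction, and sets out from phenol 22. Aldehyde 26 is homologated by the Roskamp reaction (ethyl diazoacetate, SnCl2 cat., CH2Cl2) to the β-keto ester F7. Diazo transfer (4-acetamidobenzenesulfonyl azide, Et3N, MeCN) gives the diazo keto ester F8. Rh2(OAc)4-catalysed O–H insertion of the carbenoid from F8 into phenol 22 (CH2Cl2, 40 °C) gives the α-aryloxy β-keto ester F9, which is configurationally labile at C8″. Transfer hydrogenation with RuCl(p-cymene)[(R,R)-TsDPEN] in HCO2H/Et3N, the catalyst enantiomer being chosen by the aryl ketone model, reduces the aryl ketone from one face while C8″ equilibrates. This dynamic kinetic resolution is known for α-alkoxy β-keto esters to give the syn hydroxy ester, here the (2R,3S) ester F10. LiBH4 reduction of the ester (THF, 0 °C) returns to the route at diol 29.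

Further compounds
F1 | step 8 | (R)-1-[4-(benzyloxy)-3-methoxyphenyl]prop-2-en-1-ol | O[C@H](C=C)c1ccc(OCc2ccccc2)c(OC)c1
F2 | step 8 | (S)-[4-(benzyloxy)-3-methoxyphenyl](oxiran-2-yl)methanol (carbinol carbon placed as in 5; oxirane carbon undefined) | O[C@H](C1CO1)c2ccc(OCc3ccccc3)c(OC)c2
F3 | step 8 | (S)-ArB(oxiran-2-yl)methyl (E)-3-ArC-prop-2-en-1-yl ether (ether carbon placed as in 12; oxirane carbon undefined) | C1OC1[C@@H](OC/C=C/c2cc(OC)c(O[Si](C(C)C)(C(C)C)C(C)C)c(OC)c2)c3ccc(OCc4ccccc4)c(OC)c3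
F4 | step 11 | 2-ArB-6-ArC-6-hydroxy-3-oxabicyclo[3.2.0]heptan-7-one (hydroxylated carbon undefined) | COc1cc(ccc1OCc2ccccc2)[C@@H]3OC[C@@H]4[C@H]3C(=O)C4(O)c5cc(OC)c(O[Si](C(C)C)(C(C)C)C(C)C)c(OC)c5
F5 | step 11 | methyl 2-ArB-4-(ArC-carbonyl)oxolane-3-carboxylate (2,3-trans, 3,4-cis; ring centres as in 19) | COc1cc(ccc1OCc2ccccc2)[C@@H]3OC[C@H]([C@H]3C(=O)OC)C(=O)c4cc(OC)c(O[Si](C(C)C)(C(C)C)C(C)C)c(OC)c4
F6 | step 11 | {2-ArB-4-[ArC(hydroxy)methyl]oxolan-3-yl}methanol as a mixture of C7′ epimers (ring centres as in 19) | COc1cc(ccc1OCc2ccccc2)[C@@H]3OC[C@H]([C@H]3CO)C(O)c4cc(OC)c(O[Si](C(C)C)(C(C)C)C(C)C)c(OC)c4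
F7 | step 17 | ethyl 3-{3-methoxy-4-[(triisopropylsilyl)oxy]phenyl}-3-oxopropanoate | CCOC(=O)CC(=O)c1ccc(O[Si](C(C)C)(C(C)C)C(C)C)c(OC)c1
F8 | step 17 | ethyl 2-diazo-3-{3-methoxy-4-[(triisopropylsilyl)oxy]phenyl}-3-oxopropanoate | CCOC(=O)C(=[N+]=[N-])C(=O)c1ccc(O[Si](C(C)C)(C(C)C)C(C)C)c(OC)c1
F9 | step 17 | ethyl 3-ArA-3-oxo-2-{4-[(1R,3aS,4R,6aS)-4-ArC-tetrahydro-1H,3H-furo[3,4-c]furan-1-yl]-2-methoxyphenoxy}propanoate (C2 undefined) | CCOC(=O)C(Oc1ccc(cc1OC)[C@@H]2OC[C@@H]3[C@H]2CO[C@H]3c4cc(OC)c(O[Si](C(C)C)(C(C)C)C(C)C)c(OC)c4)C(=O)c5ccc(O[Si](C(C)C)(C(C)C)C(C)C)c(OC)c5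
F10 | step 17 | ethyl (2R,3S)-3-ArA-3-hydroxy-2-{4-[(1R,3aS,4R,6aS)-4-ArC-tetrahydro-1H,3H-furo[3,4-c]furan-1-yl]-2-methoxyphenoxy}propanoate | COc1cc([C@H](O)[C@H](C(=O)OCC)Oc2ccc([C@@H]3OC[C@@H]4[C@H]3CO[C@H]4c5cc(OC)c(O[Si](C(C)C)(C(C)C)C(C)C)c(OC)c5)cc2OC)ccc1O[Si](C(C)C)(C(C)C)C(C)C
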